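**Plan**
1. Numbering: ring A is the methyl benzoate ring (C1 CO2Me, C2 OMe, C4 O-acyl); ring B is the acyl ring, C1' carrying the depside carbonyl.
2. Enabling feature: ring B is a resorcinol with C1' (carboxyl) para to the C4' hydroxyl, the C5' methyl between the C4' and C6' oxygens and the C2' methyl beside C1'. An ester-bearing isopropenylketene and 1-silyloxypropyne assemble exactly this pattern in one operation.
3. Retrosynthesis: C3'–Cl and the C6' O–Si bond go first. Ring B is then cut at C4'–C5', C6'–C1' and C3'–C4' (the C1'–C2' bond of the Wolff shift is undone) to a ring A aryl 2-diazo-4-methyl-3-oxopent-4-enoate and triisopropylsilyloxypropyne. The diazo ketoester is cut between the diazo carbon and the ketone carbon to a ring A aryl diazoacetate and methacrolein, and the depside C–O bond to the ring A phenol and bromoacetyl bromide.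
4. Forward: atraric acid gains its C5 methyl (formylation, reduction) and its C2 methyl ether (via the C4 benzyl ether) to become the ring A phenol, so ring A is never built. The hindered ester is made first with a two-carbon acyl group, and ring B is the only ring formed, on that ester, before desilylation and chlorination.
5. Stereochemistry: the target has no stereocentre and no stereogenic double bond; the stereocentres that arise on the way are racemic and are destroyed.

Key step: step 11

Remark: 1-propynyllithium is taken as the purchased form of propyne, and "ring A aryl" in the names below means 3-methoxy-4-(methoxycarbonyl)-2,5,6-trimethylphenyl.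

**Route**

Step 1
Reactants: 1 methyl 2,4-dihydroxy-3,6-dimethylbenzoate (atraric acid)
Product: 3 methyl 5-formyl-2,4-dihydroxy-3,6-dimethylbenzoate, via chloro(methoxy)methyl arene 2 (not isolated)
Conditions: Cl2CHOMe, TiCl4, CH2Cl2, 0 °C to rt; then aq. HCl
Reagents that add atoms: dichloromethyl methyl ether, COC(Cl)Cl (formyl carbon); water, O (formyl oxygen)
Why: Rieche formylation, in which the titanium-bound phenoxide steers the methoxychlorocarbenium ion to C5, the only free ring carbon (ortho to the C4 hydroxyl, para to the C2 hydroxyl), and the chloro ether 2 is hydrolysed on quench.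

Step 2
Reactants: 3 methyl 5-formyl-2,4-dihydroxy-3,6-dimethylbenzoate
Product: 5 methyl 2,4-dihydroxy-3,5,6-trimethylbenzoate, via hydroxymethyl arene 4 (not isolated)
Conditions: Et3SiH, CF3CO2H, CH2Cl2, rt
Reagents that add atoms: none
Why: Ionic hydrogenation, in which the aldehyde and then the benzylic alcohol 4 ionize easily because of the ortho and para hydroxyl groups and each cation takes hydride from the silane, while the fully substituted ring allows no Friedel–Crafts side reaction.

Step 3
Reactants: 5 methyl 2,4-dihydroxy-3,5,6-trimethylbenzoate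
Product: 6 methyl 4-(benzyloxy)-2-hydroxy-3,5,6-trimethylbenzoate
Conditions: BnBr (1.05 equiv), K2CO3, acetone, reflux
Reagents that add atoms: benzyl bromide, BrCc1ccccc1
Why: Williamson ether synthesis, selective because the C2 hydroxyl is held in a hydrogen bond to the ester carbonyl and the free C4 hydroxyl is ionized and alkylated first.

Step 4
Reactants: 6 methyl 4-(benzyloxy)-2-hydroxy-3,5,6-trimethylbenzoate
Product: 7 methyl 4-(benzyloxy)-2-methoxy-3,5,6-trimethylbenzoate
Conditions: MeI, K2CO3, DMF, 50 °C
Reagents that add atoms: iodomethane, CI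
Why: Williamson methylation of the remaining chelated phenol, which a dipolar solvent and mild heating should force, the benzyl ether keeping the C4 oxygen out of play.

Step 5
Reactants: 7 methyl 4-(benzyloxy)-2-methoxy-3,5,6-trimethylbenzoate
Product: 8 methyl 4-hydroxy-2-methoxy-3,5,6-trimethylbenzoate (ring A phenol)
Conditions: H2 (1 atm), Pd/C, EtOAc, rt
Reagents that add atoms: none
Why: Catalytic hydrogenolysis of the aryl benzyl ether frees the C4 phenol and leaves the methyl ester and methyl ether untouched.

Step 6
Reactants: 8 methyl 4-hydroxy-2-methoxy-3,5,6-trimethylbenzoate; 9 bromoacetyl bromide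
Product: 10 methyl 4-(2-bromoacetoxy)-2-methoxy-3,5,6-trimethylbenzoate
Conditions: pyridine, CH2Cl2, 0 °C
Reagents that add atoms: none
Why: O-acylation by a small, very reactive acyl bromide forms the hindered depside C–O bond while the acyl partner still has no ortho substituents.

Step 7
Reactants: 10 methyl 4-(2-bromoacetoxy)-2-methoxy-3,5,6-trimethylbenzoate
Product: 13 methyl 4-(2-diazoacetoxy)-2-methoxy-3,5,6-trimethylbenzoate, via N-alkyl ditosylhydrazide 11 (not isolated), via glyoxylate tosylhydrazone 12 (not isolated)
Conditions: TsNHNHTs, DBU, THF, 0 °C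
Reagents that add atoms: N,N'-ditosylhydrazine, Cc1ccc(cc1)S(=O)(=O)NNS(=O)(=O)c1ccc(C)cc1
Why: Diazoacetate synthesis from a bromoacetate, in which a sulfonamide nitrogen displaces bromide to give 11 and DBU then expels two sulfinate ions in turn through 12, at a temperature the di-ortho-substituted aryl ester should tolerate.

Step 8
Reactants: 13 methyl 4-(2-diazoacetoxy)-2-methoxy-3,5,6-trimethylbenzoate; 14 methacrolein
Product: 15 racemic ring A aryl 2-diazo-3-hydroxy-4-methylpent-4-enoate
Conditions: DBU (0.2 equiv), MeCN, 0 °C to rt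
Reagents that add atoms: none
Why: DBU-catalysed aldol-type 1,2-addition of the diazoacetate carbon to the aldehyde; the new carbinol stereocentre is not controlled (racemic) and is removed in step 9.

Step 9
Reactants: 15 racemic ring A aryl 2-diazo-3-hydroxy-4-methylpent-4-enoate
Product: 16 ring A aryl 2-diazo-4-methyl-3-oxopent-4-enoate
Conditions: IBX, DMSO, rt
Reagents that add atoms: none
Why: IBX oxidation of a β-hydroxy-α-diazo ester to the 2-diazo-1,3-dicarbonyl compound, which spares the diazo group and is eased by the allylic nature of the carbinol.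

Step 10
Reactants: 17 1-propynyllithium
Product: 19 triisopropyl(prop-1-yn-1-yloxy)silane, via lithium prop-1-yn-1-olate 18 (not isolated)
Conditions: t-BuOOH, LiN(SiMe3)2, THF, −78 to 0 °C; then iPr3SiOTf, −78 °C to rt
Reagents that add atoms: tert-butyl hydroperoxide, CC(C)(C)OO; triisopropylsilyl trifluoromethanesulfonate, CC(C)[Si](OS(=O)(=O)C(F)(F)F)(C(C)C)C(C)C
Why: Electrophilic oxygen transfer from lithium tert-butyl peroxide to the acetylide carbon gives ynolate 18, which the bulky silyl triflate traps on oxygen and not on carbon.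

Step 11
Reactants: 16 ring A aryl 2-diazo-4-methyl-3-oxopent-4-enoate; 19 triisopropyl(prop-1-yn-1-yloxy)silane
Product: 24 methyl 4-({4-hydroxy-2,5-dimethyl-6-[(triisopropylsilyl)oxy]benzoyl}oxy)-2-methoxy-3,5,6-trimethylbenzoate, via vinylketene 20 (not isolated), via vinylcyclobutenone 21 (not isolated), via dienylketene 22 (not isolated), via cyclohexadienone 23 (not isolated)
Conditions: hν (>300 nm, Pyrex-filtered medium-pressure Hg lamp), degassed ClCH2CH2Cl, rt; then 80 °C
Reagents that add atoms: none
Why: Proposed new method: the photochemical Wolff/siloxyalkyne benzannulation is established for α-diazo enones (Danheiser benzannulation) and the photochemical Wolff shift for 2-diazo-1,3-dicarbonyl compounds, but the two have not been joined on a 2-diazo-3-oxopent-4-enoate whose ketene carries an ester group, so the step rests on this reasoning: light expels N2 from 16, the isopropenyl group shifts from the ketone carbon to the diazo carbon (C1'–C2') to give vinylketene 20, and the nucleophilic methyl-bearing carbon of 19 attacks the ketene carbonyl carbon in a (2+2) addition (C4'–C5', C6'–C1') that gives cyclobutenone 21. At 80 °C 21 opens by four-electron electrocyclic cleavage of the bond between its carbonyl and quaternary carbons to dienylketene 22, ring B closes by thermal disrotatory six-electron electrocyclization between C3' and C4' to dienone 23, and enolization gives phenol 24 with the silyl group still on the C6' oxygen. Ring B is the only ring that remains and it is closed by the 6π electrocyclization, the four-membered ring of 21 being a transient (2+2) adduct. No stereocentre is formed in 24, since the quaternary carbon of racemic 21 is lost on ring opening. Three selectivities are needed: vinyl rather than aryloxy migration in the Wolff shift, which the much higher migratory aptitude of carbon groups over alkoxy groups should provide; methyl at C5' and silyloxy at C6', which follow from the polarization of the ynol ether against the electrophilic ketene carbon; and carbon rather than ester-oxygen closure of the ketene–alkyne adduct, expected because an aryl ester carbonyl is a poor heterodiene terminus and because ring opening of 21 is reversible while aromatization removes the isomer of 22 that can cyclize. Irradiation above 300 nm addresses the diazo dicarbonyl chromophore and should leave the ring A benzoate and the aryl ester (photo-Fries cleavage) unexcited.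

Step 12
Reactants: 24 methyl 4-({4-hydroxy-2,5-dimethyl-6-[(triisopropylsilyl)oxy]benzoyl}oxy)-2-methoxy-3,5,6-trimethylbenzoate
Product: 25 methyl 4-[(4,6-dihydroxy-2,5-dimethylbenzoyl)oxy]-2-methoxy-3,5,6-trimethylbenzoate
Conditions: Bu4NF, AcOH, THF, 0 °C
Reagents that add atoms: none
Why: Fluoride-induced cleavage of the aryl silyl ether through pentacoordinate silicon, with acetic acid buffering the liberated phenoxide so that the depside ester is not attacked.

Step 13
Reactants: 25 methyl 4-[(4,6-dihydroxy-2,5-dimethylbenzoyl)oxy]-2-methoxy-3,5,6-trimethylbenzoate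
Product: 26 methyl 4-[(3-chloro-4,6-dihydroxy-2,5-dimethylbenzoyl)oxy]-2-methoxy-3,5,6-trimethylbenzoate (target)
Conditions: SO2Cl2 (1.05 equiv), Et2O, 0 °C
Reagents that add atoms: sulfuryl chloride, O=S(=O)(Cl)Cl
Why: Electrophilic aromatic chlorination, directed to C3' because it is the only unsubstituted aromatic carbon in the molecule and lies ortho to the C4' hydroxyl and para to the C6' hydroxyl.

**Compound list**
1 | methyl 2,4-dihydroxy-3,6-dimethylbenzoate (atraric acid) | COC(=O)c1c(C)cc(O)c(C)c1O | starting material
2 | methyl 5-[chloro(methoxy)methyl]-2,4-dihydroxy-3,6-dimethylbenzoate (racemic) | COC(=O)c1c(C)c(C(Cl)OC)c(O)c(C)c1O | intermediate (not isolated)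
3 | methyl 5-formyl-2,4-dihydroxy-3,6-dimethylbenzoate | COC(=O)c1c(C)c(C=O)c(O)c(C)c1O | intermediate
4 | methyl 2,4-dihydroxy-5-(hydroxymethyl)-3,6-dimethylbenzoate | COC(=O)c1c(C)c(CO)c(O)c(C)c1O | intermediate (not isolated)
5 | methyl 2,4-dihydroxy-3,5,6-trimethylbenzoate | COC(=O)c1c(C)c(C)c(O)c(C)c1O | intermediate
6 | methyl 4-(benzyloxy)-2-hydroxy-3,5,6-trimethylbenzoate | COC(=O)c1c(C)c(C)c(OCc2ccccc2)c(C)c1O | intermediate
7 | methyl 4-(benzyloxy)-2-methoxy-3,5,6-trimethylbenzoate | COC(=O)c1c(C)c(C)c(OCc2ccccc2)c(C)c1OC | intermediate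
8 | methyl 4-hydroxy-2-methoxy-3,5,6-trimethylbenzoate (ring A phenol) | COC(=O)c1c(C)c(C)c(O)c(C)c1OC | intermediate
9 | bromoacetyl bromide | BrCC(Br)=O | starting material
10 | methyl 4-(2-bromoacetoxy)-2-methoxy-3,5,6-trimethylbenzoate | COC(=O)c1c(C)c(C)c(OC(=O)CBr)c(C)c1OC | intermediate
11 | methyl 4-({[1,2-bis(4-methylbenzenesulfonyl)hydrazinyl]acetyl}oxy)-2-methoxy-3,5,6-trimethylbenzoate | COC(=O)c1c(C)c(C)c(OC(=O)CN(NS(=O)(=O)c2ccc(C)cc2)S(=O)(=O)c2ccc(C)cc2)c(C)c1OC | intermediate (not isolated)
12 | methyl 2-methoxy-3,5,6-trimethyl-4-({(2E)-[2-(4-methylbenzenesulfonyl)hydrazinylidene]acetyl}oxy)benzoate | COC(=O)c1c(C)c(C)c(OC(=O)/C=N/NS(=O)(=O)c2ccc(C)cc2)c(C)c1OC | intermediate (not isolated)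
13 | methyl 4-(2-diazoacetoxy)-2-methoxy-3,5,6-trimethylbenzoate | COC(=O)c1c(C)c(C)c(OC(=O)C=[N+]=[N-])c(C)c1OC | intermediate
14 | methacrolein | C=C(C)C=O | starting material
15 | 3-methoxy-4-(methoxycarbonyl)-2,5,6-trimethylphenyl 2-diazo-3-hydroxy-4-methylpent-4-enoate (racemic) | COC(=O)c1c(C)c(C)c(OC(=O)C(=[N+]=[N-])C(O)C(C)=C)c(C)c1OC | intermediate
16 | 3-methoxy-4-(methoxycarbonyl)-2,5,6-trimethylphenyl 2-diazo-4-methyl-3-oxopent-4-enoate | COC(=O)c1c(C)c(C)c(OC(=O)C(=[N+]=[N-])C(=O)C(C)=C)c(C)c1OC | intermediate
17 | 1-propynyllithium | [Li]C#CC | starting material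
18 | lithium prop-1-yn-1-olate | CC#C[O-].[Li+] | intermediate (not isolated)
19 | triisopropyl(prop-1-yn-1-yloxy)silane | CC#CO[Si](C(C)C)(C(C)C)C(C)C | intermediate
20 | 3-methoxy-4-(methoxycarbonyl)-2,5,6-trimethylphenyl 3-methyl-2-(oxomethylidene)but-3-enoate (vinylketene) | COC(=O)c1c(C)c(C)c(OC(=O)C(=C=O)C(C)=C)c(C)c1OC | intermediate (not isolated)
21 | 3-methoxy-4-(methoxycarbonyl)-2,5,6-trimethylphenyl 3-methyl-4-oxo-1-(prop-1-en-2-yl)-2-[(triisopropylsilyl)oxy]cyclobut-2-ene-1-carboxylate (racemic) | COC(=O)c1c(C)c(C)c(OC(=O)C2(C(C)=C)C(=O)C(C)=C2O[Si](C(C)C)(C(C)C)C(C)C)c(C)c1OC | intermediate (not isolated)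
22 | 3-methoxy-4-(methoxycarbonyl)-2,5,6-trimethylphenyl (2Z)-4-methyl-5-oxo-2-(prop-1-en-2-yl)-3-[(triisopropylsilyl)oxy]penta-2,4-dienoate (dienylketene) | COC(=O)c1c(C)c(C)c(OC(=O)/C(C(C)=C)=C(\O[Si](C(C)C)(C(C)C)C(C)C)C(C)=C=O)c(C)c1OC | intermediate (not isolated)
23 | 3-methoxy-4-(methoxycarbonyl)-2,5,6-trimethylphenyl 2,5-dimethyl-4-oxo-6-[(triisopropylsilyl)oxy]cyclohexa-1,5-diene-1-carboxylate | COC(=O)c1c(C)c(C)c(OC(=O)C2=C(C)CC(=O)C(C)=C2O[Si](C(C)C)(C(C)C)C(C)C)c(C)c1OC | intermediate (not isolated)
24 | methyl 4-({4-hydroxy-2,5-dimethyl-6-[(triisopropylsilyl)oxy]benzoyl}oxy)-2-methoxy-3,5,6-trimethylbenzoate | COC(=O)c1c(C)c(C)c(OC(=O)c2c(C)cc(O)c(C)c2O[Si](C(C)C)(C(C)C)C(C)C)c(C)c1OC | intermediate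
25 | methyl 4-[(4,6-dihydroxy-2,5-dimethylbenzoyl)oxy]-2-methoxy-3,5,6-trimethylbenzoate | COC(=O)c1c(C)c(C)c(OC(=O)c2c(C)cc(O)c(C)c2O)c(C)c1OC | intermediate
26 | methyl 4-[(3-chloro-4,6-dihydroxy-2,5-dimethylbenzoyl)oxy]-2-methoxy-3,5,6-trimethylbenzoate | COC(=O)c1c(C)c(C)c(OC(=O)c2c(C)c(Cl)c(O)c(C)c2O)c(C)c1OC | target

**Count**
Total step count: 13. Longest linear sequence: 12 steps (steps 1–9 and 11–13, from compound 1); step 10 is a one-step branch.

**Steps most likely to fail**

Step 11 (proposed new method). Ring B may fail to close in several ways: the ester-bearing ketene may be intercepted through its ester carbonyl (oxygen closure instead of carbon closure) or dimerize, the aryl ester may be cleaved photochemically, or the cyclobutenone may open with the ester turned toward the ketene. The fallback uses known depside chemistry, sets out from compounds 1 and 8 and returns at compound 25; ring B is taken ready-made from atraric acid instead of being built. Compound 1 is benzylated on both hydroxyls (BnBr, K2CO3, DMF, 80 °C) to methyl 2,4-bis(benzyloxy)-3,6-dimethylbenzoate F1, which is saponified (KOH, aqueous DMSO, 90 °C) to 2,4-bis(benzyloxy)-3,6-dimethylbenzoic acid F2. F2 and phenol 8 are joined with (CF3CO)2O in toluene, an esterification through the mixed anhydride that tolerates two ortho substituents on each partner, to 3-methoxy-4-(methoxycarbonyl)-2,5,6-trimethylphenyl 2,4-bis(benzyloxy)-3,6-dimethylbenzoate F3. Hydrogenolysis of both benzyl ethers (H2, Pd/C, EtOAc) should then give 25, which enters step 13.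

Step 8. The 1,2-addition may be outrun by attack of the diazo carbon on the conjugated double bond of methacrolein (dipolar cycloaddition or conjugate addition), by base-induced polymerization of the enal, or by DBU-mediated acyl transfer from the aryl ester. The fallback sets out from compound 10 and returns at compound 16; the carbon chain is completed before the diazo group is introduced, so steps 7 to 9 are bypassed. Reformatsky addition of 10 (Zn dust, THF) to methacrolein 14 should give racemic 3-methoxy-4-(methoxycarbonyl)-2,5,6-trimethylphenyl 3-hydroxy-4-methylpent-4-enoate F4. Dess–Martin oxidation should give the vinylic β-keto ester 3-methoxy-4-(methoxycarbonyl)-2,5,6-trimethylphenyl 4-methyl-3-oxopent-4-enoate F5, and Regitz diazo transfer (4-acetamidobenzenesulfonyl azide, Et3N, MeCN, 0 °C) compound 16.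

Step 10. Oxygen transfer to the poorly soluble acetylide may be incomplete, silylation may occur on carbon, or the small siloxyalkyne may be hydrolysed or lost by evaporation during isolation. The fallback is a Kowalski ester homologation that sets out from purchased ethyl acetate and returns at compound 18. Dibromomethyllithium F6, made from CH2Br2 and lithium 2,2,6,6-tetramethylpiperidide at −78 °C, adds to ethyl acetate, and LiN(SiMe3)2 completes the conversion into lithium 1,1-dibromoprop-1-en-2-olate F7. n-BuLi then exchanges one bromine and the carbenoid rearranges on warming to ynolate 18, which is silylated on oxygen (iPr3SiCl) as in the second half of step 10.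

**Further compounds**
F1 | step 11 | methyl 2,4-bis(benzyloxy)-3,6-dimethylbenzoate | COC(=O)c1c(C)cc(OCc2ccccc2)c(C)c1OCc3ccccc3
F2 | step 11 | 2,4-bis(benzyloxy)-3,6-dimethylbenzoic acid | OC(=O)c1c(C)cc(OCc2ccccc2)c(C)c1OCc3ccccc3
F3 | step 11 | 3-methoxy-4-(methoxycarbonyl)-2,5,6-trimethylphenyl 2,4-bis(benzyloxy)-3,6-dimethylbenzoate | COC(=O)c1c(C)c(C)c(OC(=O)c2c(C)cc(OCc3ccccc3)c(C)c2OCc4ccccc4)c(C)c1OC
F4 | step 8 | 3-methoxy-4-(methoxycarbonyl)-2,5,6-trimethylphenyl 3-hydroxy-4-methylpent-4-enoate (racemic) | COC(=O)c1c(C)c(C)c(OC(=O)CC(O)C(C)=C)c(C)c1OC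
F5 | step 8 | 3-methoxy-4-(methoxycarbonyl)-2,5,6-trimethylphenyl 4-methyl-3-oxopent-4-enoate | COC(=O)c1c(C)c(C)c(OC(=O)CC(=O)C(C)=C)c(C)c1OC
F6 | step 10 | dibromomethyllithium | [Li]C(Br)Br
F7 | step 10 | lithium 1,1-dibromoprop-1-en-2-olate | CC([O-])=C(Br)Br.[Li+]
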